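**Strategy.** The lower epicatechin unit is disconnected across its pyran ring C at O1–C2 and C4–C4a. This leaves a benzylated, C8-brominated epicatechin-(4β→6)-epicatechin dimer carrying a 2,4,6-trihydroxyphenyl group at C4, and a three-carbon epoxy carbinol. Ring A of this unit is a phloroglucinol ring with O1 para to the interflavan carbon C6, so the dimer cation can be trapped by symmetric phloroglucinol and no C6/C8 problem arises. The key step then joins the epoxy carbinol to the unhindered para hydroxyl and an adjacent ring CH in one pot (Mitsunobu etherification, then epoxide–arene cyclisation), setting C2 by inversion and carrying C3 over from the epoxide.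

Key step: step 9

Remark: the target is read as epicatechin-(4β→6)-epicatechin-(4β→6)-epicatechin (all units 2R,3R, each interflavan bond trans to the neighbouring 3-OH); flavan numbering is used for the upper, middle and lower units, and (−)-epicatechin is taken as a commercial starting material for the upper and middle units.

**Step 1**
Reactants: 1 (−)-epicatechin
Product: 2 5,7,3',4'-tetra-O-benzyl-(−)-epicatechin
Conditions: BnBr, K2CO3, DMF, 0 °C → rt
Reagents that add atoms: benzyl bromide, BrCc1ccccc1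
Why: Williamson etherification should alkylate the four acidic phenols and leave the secondary 3-OH free; no stereocentre is touched.

**Step 2**
Reactants: 2 5,7,3',4'-tetra-O-benzyl-(−)-epicatechin
Product: 3 8-bromo-5,7,3',4'-tetra-O-benzyl-(−)-epicatechin
Conditions: NBS, CH2Cl2, −40 °C → rt
Reagents that add atoms: N-bromosuccinimide, O=C1CCC(=O)N1Br
Why: Electrophilic aromatic bromination of the 5,7-dialkoxy ring A should go to C8, its most reactive position, which installs the blocking group that later forces C6 attack.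

**Step 3**
Reactants: 3 8-bromo-5,7,3',4'-tetra-O-benzyl-(−)-epicatechin
Product: 4 8-bromo-5,7,3',4'-tetra-O-benzyl-4β-(2-ethoxyethoxy)epicatechin
Conditions: DDQ, 2-ethoxyethanol, CH2Cl2, rt
Reagents that add atoms: 2-ethoxyethanol, CCOCCO
Why: DDQ benzylic oxidation (hydride abstraction at C4, stabilised by the ring A oxygens) gives a cation that the alcohol should capture anti to the 2-aryl and 3-OH groups, setting the 4β (3,4-trans) ether.

**Step 4**
Reactants: 3 8-bromo-5,7,3',4'-tetra-O-benzyl-(−)-epicatechin (excess, nucleophile); 4 8-bromo-5,7,3',4'-tetra-O-benzyl-4β-(2-ethoxyethoxy)epicatechin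
Product: 5 [8-bromo-tetra-O-benzylepicatechin]-(4β→6)-[8-bromo-tetra-O-benzylepicatechin]
Conditions: Me3SiOSO2CF3 (cat.), CH2Cl2, −78 °C; excess 3 recovered
Reagents that add atoms: none
Why: Lewis-acid-promoted Friedel–Crafts alkylation by the flavan-4-yl cation; C8 is blocked in both partners, so the only free ring A carbon of 3 is C6, and attack anti to the 2-aryl and 3-OH groups should set the 4β bond.

**Step 5**
Reactants: 5 [8-bromo-tetra-O-benzylepicatechin]-(4β→6)-[8-bromo-tetra-O-benzylepicatechin]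
Product: 6 dimer 5 carrying a 4β-(2-ethoxyethoxy) group on its lower unit
Conditions: DDQ, 2-ethoxyethanol, CH2Cl2, rt
Reagents that add atoms: 2-ethoxyethanol, CCOCCO
Why: The same DDQ benzylic oxidation should act at the only benzylic CH2 (C4 of the lower unit), the tertiary C4–H of the upper unit being shielded, with alcohol capture again anti to the 2-aryl and 3-OH groups (4β).

**Step 6**
Reactants: 6 dimer with lower-unit 4β-(2-ethoxyethoxy) group; 7 phloroglucinol (large excess)
Product: 8 dimer 5 carrying a 4β-(2,4,6-trihydroxyphenyl) group on its lower unit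
Conditions: BF3·OEt2 (cat.), THF/CH2Cl2, −40 → 0 °C
Reagents that add atoms: none
Why: Friedel–Crafts capture of the dimeric C4 cation by symmetric phloroglucinol can give only one regioisomer, the excess suppresses double alkylation, and approach anti to the 2-aryl and 3-OH groups should set the 4β centre.

**Step 7**
Reactants: 9 3,4-bis(benzyloxy)benzaldehyde
Product: 10 rac-1-[3,4-bis(benzyloxy)phenyl]prop-2-en-1-ol
Conditions: CH2=CHMgBr, THF, −78 → 0 °C; then aq. NH4Cl
Reagents that add atoms: vinylmagnesium bromide, C=C[Mg]Br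
Why: Grignard 1,2-addition to the aldehyde gives the racemic aryl vinyl carbinol.

**Step 8**
Reactants: 10 rac-1-[3,4-bis(benzyloxy)phenyl]prop-2-en-1-ol
Product: 11 (S)-[3,4-bis(benzyloxy)phenyl][(R)-oxiran-2-yl]methanol (erythro)
Conditions: Ti(OiPr)4 (cat.), L-(+)-DIPT, t-BuOOH (0.5 equiv), 4 Å molecular sieves, CH2Cl2, −20 °C; unreacted (S)-10 separated
Reagents that add atoms: tert-butyl hydroperoxide, CC(C)(C)OO
Why: In the Sharpless kinetic resolution the (R)-carbinol should be epoxidised fast with L-(+)-DIPT on the face fixed by the tartrate, giving the erythro epoxy alcohol (carbinol S by selection of the enantiomer, oxirane R by reagent control).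

**Step 9**
Reactants: 8 dimer with lower-unit 4β-(2,4,6-trihydroxyphenyl) group; 11 (S)-[3,4-bis(benzyloxy)phenyl][(R)-oxiran-2-yl]methanol (1.1 equiv)
Product: 13 [8-bromo-tetra-O-benzylepicatechin]-(4β→6)-[8-bromo-tetra-O-benzylepicatechin]-(4β→6)-[3',4'-di-O-benzylepicatechin], via aryl ether epoxide 12 (not isolated)
Conditions: PPh3, DIAD, CH2Cl2/toluene, −20 °C → rt; then (CF3)2CHOH added to the same flask, rt
Reagents that add atoms: none
Why: The betaine from PPh3 and DIAD activates the carbinol of 11 and the phenoxide of 8 displaces it in an SN2 Mitsunobu etherification that forms O1–C2 with inversion; the ionising hydrogen-bond donor (CF3)2CHOH then activates the terminal oxirane of 12, and the electron-rich ring carbon next to the new ether oxygen opens it in an intramolecular Friedel–Crafts alkylation that forms C4–C4a. The closest known reaction type is the stepwise Mitsunobu etherification and acid-promoted epoxide–arene cycloalkylation route to 2-arylchroman-3-ols, run here in one flask as a formal (3+3) annulation. Ring C of the lower unit closes in the 6-endo mode at the unsubstituted oxirane carbon, which is favoured over 5-exo attack at the substituted carbon, so the C3–O bond is never broken. C2 is set by the inversion at the S carbinol carbon of 11 and C3 is carried over unchanged from the R oxirane carbon, which gives the 2,3-cis (2R,3R) unit by reagent control, independent of the remote stereocentres. The step needs site selectivity among three phenols, which the bulky flavan-4-yl substituent should secure by shielding the two ortho hydroxyls and leaving the para hydroxyl (the future O1) exposed; the two ring CH positions beside it are equivalent, so either closure gives the 4→6 connectivity. It also needs substitution without benzylic ionisation, which the electron-withdrawing oxirane next to the carbinol carbon and the low temperature should secure.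

**Step 10**
Reactants: 13 decabenzyl dibromo trimer
Product: 14 epicatechin-(4β→6)-epicatechin-(4β→6)-epicatechin (CNP0163146.2)
Conditions: H2 (1 atm), Pd(OH)2/C, NaOAc, THF/MeOH/H2O, rt
Reagents that add atoms: none
Why: Hydrogenolysis should cleave the ten benzyl ethers and both aryl C–Br bonds in one operation, NaOAc buffering the HBr so that the acid-labile interflavan bonds and all stereocentres remain untouched.

**Compound list**

1 | (−)-epicatechin, (2R,3R)-2-(3,4-dihydroxyphenyl)chromane-3,5,7-triol | Oc1cc(O)c2c(c1)O[C@H](c1ccc(O)c(O)c1)[C@H](O)C2 | starting material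

2 | 5,7,3',4'-tetra-O-benzyl-(−)-epicatechin (2R,3R) | O(Cc4ccccc4)c1cc(OCc4ccccc4)c2c(c1)O[C@H](c1ccc(OCc4ccccc4)c(OCc4ccccc4)c1)[C@H](O)C2 | intermediate

3 | 8-bromo-5,7,3',4'-tetra-O-benzyl-(−)-epicatechin | O(Cc4ccccc4)c1cc(OCc4ccccc4)c2c(c1Br)O[C@H](c1ccc(OCc4ccccc4)c(OCc4ccccc4)c1)[C@H](O)C2 | intermediate

4 | 8-bromo-5,7,3',4'-tetra-O-benzyl-4β-(2-ethoxyethoxy)epicatechin (2,3-cis, 3,4-trans) | O(Cc4ccccc4)c1cc(OCc4ccccc4)c2c(c1Br)O[C@H](c1ccc(OCc4ccccc4)c(OCc4ccccc4)c1)[C@H](O)[C@H]2OCCOCC | intermediate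

5 | [8-bromo-5,7,3',4'-tetra-O-benzylepicatechin]-(4β→6)-[8-bromo-5,7,3',4'-tetra-O-benzylepicatechin] | O(Cc4ccccc4)c1cc(OCc4ccccc4)c2c(c1Br)O[C@H](c1ccc(OCc4ccccc4)c(OCc4ccccc4)c1)[C@H](O)[C@H]2c1c(OCc4ccccc4)c(Br)c2c(c1OCc4ccccc4)C[C@@H](O)[C@@H](c1ccc(OCc4ccccc4)c(OCc4ccccc4)c1)O2 | intermediate

6 | dimer 5 with a 4β-(2-ethoxyethoxy) group on the lower unit (3,4-trans) | O(Cc4ccccc4)c1cc(OCc4ccccc4)c2c(c1Br)O[C@H](c1ccc(OCc4ccccc4)c(OCc4ccccc4)c1)[C@H](O)[C@H]2c1c(OCc4ccccc4)c(Br)c2c(c1OCc4ccccc4)[C@H](OCCOCC)[C@@H](O)[C@@H](c1ccc(OCc4ccccc4)c(OCc4ccccc4)c1)O2 | intermediate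

7 | phloroglucinol (benzene-1,3,5-triol) | Oc1cc(O)cc(O)c1 | starting material

8 | dimer 5 with a 4β-(2,4,6-trihydroxyphenyl) group on the lower unit (3,4-trans) | O(Cc4ccccc4)c1cc(OCc4ccccc4)c2c(c1Br)O[C@H](c1ccc(OCc4ccccc4)c(OCc4ccccc4)c1)[C@H](O)[C@H]2c1c(OCc4ccccc4)c(Br)c2c(c1OCc4ccccc4)[C@H](c1c(O)cc(O)cc1O)[C@@H](O)[C@@H](c1ccc(OCc4ccccc4)c(OCc4ccccc4)c1)O2 | intermediate

9 | 3,4-bis(benzyloxy)benzaldehyde | O=Cc1ccc(OCc2ccccc2)c(OCc2ccccc2)c1 | starting material

10 | rac-1-[3,4-bis(benzyloxy)phenyl]prop-2-en-1-ol | C=CC(O)c1ccc(OCc2ccccc2)c(OCc2ccccc2)c1 | intermediate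

11 | (S)-[3,4-bis(benzyloxy)phenyl][(R)-oxiran-2-yl]methanol (erythro) | C1O[C@H]1[C@@H](O)c1ccc(OCc2ccccc2)c(OCc2ccccc2)c1 | intermediate

12 | aryl ether epoxide: 8 etherified at the 4-OH of the trihydroxyphenyl ring (para to the flavanyl carbon) with the (R)-[3,4-bis(benzyloxy)phenyl][(R)-oxiran-2-yl]methyl group | O(Cc4ccccc4)c1cc(OCc4ccccc4)c2c(c1Br)O[C@H](c1ccc(OCc4ccccc4)c(OCc4ccccc4)c1)[C@H](O)[C@H]2c1c(OCc4ccccc4)c(Br)c2c(c1OCc4ccccc4)[C@H](c1c(O)cc(O[C@H](c3ccc(OCc4ccccc4)c(OCc4ccccc4)c3)[C@H]5CO5)cc1O)[C@@H](O)[C@@H](c1ccc(OCc4ccccc4)c(OCc4ccccc4)c1)O2 | intermediate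

13 | [8-bromo-5,7,3',4'-tetra-O-benzylepicatechin]-(4β→6)-[8-bromo-5,7,3',4'-tetra-O-benzylepicatechin]-(4β→6)-[3',4'-di-O-benzylepicatechin], lower unit 2R,3R with free 3-, 5- and 7-OH | O(Cc4ccccc4)c1cc(OCc4ccccc4)c2c(c1Br)O[C@H](c1ccc(OCc4ccccc4)c(OCc4ccccc4)c1)[C@H](O)[C@H]2c1c(OCc4ccccc4)c(Br)c2c(c1OCc4ccccc4)[C@H](c1c(O)cc3c(c1O)C[C@@H](O)[C@@H](c1ccc(OCc4ccccc4)c(OCc4ccccc4)c1)O3)[C@@H](O)[C@@H](c1ccc(OCc4ccccc4)c(OCc4ccccc4)c1)O2 | intermediate

14 | epicatechin-(4β→6)-epicatechin-(4β→6)-epicatechin (CNP0163146.2) | Oc1cc(O)c2c(c1)O[C@H](c1ccc(O)c(O)c1)[C@H](O)[C@H]2c1c(O)cc2c(c1O)[C@H](c1c(O)cc3c(c1O)C[C@@H](O)[C@@H](c1ccc(O)c(O)c1)O3)[C@@H](O)[C@@H](c1ccc(O)c(O)c1)O2 | target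

**Count.** Total: 10 steps. Longest linear sequence: 8 steps (steps 1, 2, 3, 4, 5, 6, 9, 10).

**Steps most likely to fail**

Step 9 (key step). The etherification may not discriminate well enough between the para hydroxyl and the two shielded ortho hydroxyls, which would lead on to the 4→8-type isomer. Partial ionisation at the electron-rich benzylic carbinol would also erode the configuration at C2. The fallback gives up the late construction of ring C and brings the lower unit in intact: it sets out from 6 and 3, which are coupled at C6 of 3 (Me3SiOSO2CF3 cat., CH2Cl2, −78 °C, C8 blocked by bromine) to give the fully benzylated tribromo trimer F1. Hydrogenolysis of F1 (H2, Pd(OH)2/C, NaOAc, THF/MeOH/H2O) then comes back to the route at 14.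

Step 5. Hydride abstraction may compete at the doubly benzylic C4–H of the upper unit, the product may be over-oxidised to the 4-ketone, or oxidation of the brominated, hindered dimer may stall. The fallback replaces late oxidation by orthogonal leaving groups and sets out from 4. Compound 4 is converted with 2,6-dimethylbenzenethiol and BF3·OEt2 (CH2Cl2, −78 °C) into 8-bromo-tetra-O-benzyl-4β-(2,6-dimethylphenylthio)epicatechin F2. An excess of F2 is coupled at its C6 with 4 under Me3SiOSO2CF3 (cat.) at −78 °C, conditions that should leave the sulfide untouched, to give the dimeric 4β-thioether F3. Thiophilic activation of F3 with AgBF4 in THF at 0 °C in the presence of excess 7 should then give the triol, coming back to the route at 8.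

Step 8. The titanium alkoxide may open the acid-sensitive, electron-rich epoxy carbinol, and the enantiomers may not be discriminated well enough when the epoxide, not the recovered alcohol, is the wanted product. The fallback separates the two stereochemical tasks and sets out from 10. Lipase-catalysed acetylation (Candida antarctica lipase B, vinyl acetate, t-BuOMe, rt) should acylate the R enantiomer to give (R)-1-[3,4-bis(benzyloxy)phenyl]prop-2-en-1-yl acetate F4, which is separated from the S alcohol. Methanolysis (K2CO3, MeOH) gives (R)-1-[3,4-bis(benzyloxy)phenyl]prop-2-en-1-ol F5. Hydroxyl-directed epoxidation (VO(acac)2 cat., t-BuOOH, CH2Cl2, 0 °C) should favour the erythro epoxide, which after chromatography comes back to the route at 11.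

**Further compounds**

F1 | step 9 | [8-bromo-5,7,3',4'-tetra-O-benzylepicatechin]-(4β→6)-[8-bromo-5,7,3',4'-tetra-O-benzylepicatechin]-(4β→6)-[8-bromo-5,7,3',4'-tetra-O-benzylepicatechin] | O(Cc4ccccc4)c1cc(OCc4ccccc4)c2c(c1Br)O[C@H](c1ccc(OCc4ccccc4)c(OCc4ccccc4)c1)[C@H](O)[C@H]2c1c(OCc4ccccc4)c(Br)c2c(c1OCc4ccccc4)[C@H](c1c(OCc4ccccc4)c(Br)c3c(c1OCc4ccccc4)C[C@@H](O)[C@@H](c1ccc(OCc4ccccc4)c(OCc4ccccc4)c1)O3)[C@@H](O)[C@@H](c1ccc(OCc4ccccc4)c(OCc4ccccc4)c1)O2

F2 | step 5 | 8-bromo-5,7,3',4'-tetra-O-benzyl-4β-(2,6-dimethylphenylthio)epicatechin | O(Cc4ccccc4)c1cc(OCc4ccccc4)c2c(c1Br)O[C@H](c1ccc(OCc4ccccc4)c(OCc4ccccc4)c1)[C@H](O)[C@H]2Sc1c(C)cccc1C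

F3 | step 5 | dimer 5 with a 4β-(2,6-dimethylphenylthio) group on the lower unit | O(Cc4ccccc4)c1cc(OCc4ccccc4)c2c(c1Br)O[C@H](c1ccc(OCc4ccccc4)c(OCc4ccccc4)c1)[C@H](O)[C@H]2c1c(OCc4ccccc4)c(Br)c2c(c1OCc4ccccc4)[C@H](Sc1c(C)cccc1C)[C@@H](O)[C@@H](c1ccc(OCc4ccccc4)c(OCc4ccccc4)c1)O2

F4 | step 8 | (R)-1-[3,4-bis(benzyloxy)phenyl]prop-2-en-1-yl acetate | C=C[C@@H](OC(C)=O)c1ccc(OCc2ccccc2)c(OCc2ccccc2)c1

F5 | step 8 | (R)-1-[3,4-bis(benzyloxy)phenyl]prop-2-en-1-ol | C=C[C@@H](O)c1ccc(OCc2ccccc2)c(OCc2ccccc2)c1
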